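Two questions stand over this flask, and you answer them from two runs that were charged alike in starting material.

| flask | starting material | coupling partner | time |
|---|---|---|---|
| east | 0.300 M | 0.300 M |  |
| south-west | 0.300 M | 0.150 M |  |
| north-east | 0.0600 M | 0.300 M | 120 min |

- east run (time / min: [product] / M): 4.8: 0.0156; 8.2: 0.0274; 14: 0.0358; 24: 0.0601; 41: 0.0917; 70: 0.1333; 120: 0.1698
- south-west run (time / min: [product] / M): 4.8: 0.0110; 8.2: 0.0142; 14: 0.0189; 24: 0.0286; 41: 0.0474; 70: 0.0722; 120: 0.0961

(readings scatter by 0.002 M)

- Overall: starting material + coupling partner -> product.
- Constant volume, constant temperature.
- What is held in complexes is read along with the free species.
- "The second partner" is coupling partner.
- An order is taken over about fifteen percent of the charge, up and down.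

- order of the initial rate in [coupling partner], near the charge of the east run, the rate being that where two percent of its starting material are product
- product in the north-east run at 120 min, as a share of the starting material charged

First comes the order in coupling partner. With half the coupling partner, the south-west run shows at 24 min 0.476 of the product of the east run, so the order reads about 1.07, and you carry the rate as proportional to the coupling partner.

That raises the second question, what the north-east run does. Its starting material is 20.0% of its coupling partner, so starting material is the limiting reagent. The east run, with equal charges, reads at its last point 0.0362 /M/min for the apparent constant k_a, the rate divided by the starting material and the coupling partner still unreacted, averaged from the start to that reading. Carried unchanged into the second-order integrated form for unequal charges, k_a gives your reckoning of 69.7% at 120 min. You hold it loosely, though, since the last reading of the east run leaves 0.130 M of starting material unreacted, more than the north-east run starts with.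

The forecast gives order 1 (0.75 to 1.2) and 69% (58% to 80%), a yield slightly lower than yours, and says of it: “The order in starting material at low charge is untested directly, so the range is wider.”

The flask gives order 1.0 and 79.2%, which is 10 percentage points above the forecast, and a power-law fit to the two runs gives 78.9% for the north-east run.

    starting material + coupling partner → product (0.05208 /M/min)
    2 starting material ⇌ idle substrate dimer, settled at all times (1.320 /M)

Reckoned back from that yield, k_a in the north-east run is 0.0486 /M/min, higher than the east reading by a factor of 1.34. In the south-west run, the east k_a puts 0.0750 M of product, a quarter of the starting material charged, at 74.6 min, and that run reached it at 75.9 min.

All runs are calculated with made-up constants, noise included.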